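**Strategy.** The cis-fused bis-pyran is cut at the ring-fusion bond C-b–C-c (shared by both pyran rings) and at the O-1–C4 enol-ether bond of quinolone A. One acid-catalysed domino joins aldehyde 7 (quinolone B with a C3 4-methylpentadienyl group and a C4 O–CMe2–CHO arm) and methoxyquinolinone 8: carbonyl–diene cyclisation forms C-b–C-c and closes ring 2 (gem-dimethylpyran); the allyl cation, whose gem-dimethyl end becomes the isobutenyl group, alkylates C3 of 8 at C-a; the new hydroxyl then displaces methoxide at C4, closing ring 1 (pyran on quinolone A). It exploits that C-c is a diene terminus and C4 of quinolone A a vinylogous ester carbon. (C-a: isobutenyl-bearing CH; C-b: O-bearing fusion CH; C-c: other fusion CH.)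

Key step: step 6

The acid catalyst is used as the enantiomer that favours the aldehyde face leading to the (S,S) ring fusion.

Step 1
Reactants: 1 4-hydroxy-1-methylquinolin-2(1H)-one; 2 ethyl 2-bromo-2-methylpropanoate
Product: 3 ethyl 2-methyl-2-[(1-methyl-2-oxo-1,2-dihydroquinolin-4-yl)oxy]propanoate
Conditions: Cs2CO3, DMF, 70 °C
Reagents that add atoms: none
Why: Williamson-type O-alkylation in which the caesium 4-oxide of 1 displaces bromide at the carbonyl-activated tertiary carbon of 2 (the way aryloxyisobutyrates are made), the hard O4 being preferred over C3, where attack would join two fully substituted carbons.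

Step 2
Reactants: 3 ethyl 2-methyl-2-[(1-methyl-2-oxo-1,2-dihydroquinolin-4-yl)oxy]propanoate
Product: 4 ethyl 2-[(3-bromo-1-methyl-2-oxo-1,2-dihydroquinolin-4-yl)oxy]-2-methylpropanoate
Conditions: N-bromosuccinimide, MeCN, 0 °C to 20 °C
Reagents that add atoms: N-bromosuccinimide, O=C1CCC(=O)N1Br
Why: Electrophilic bromination with N-bromosuccinimide at C3, the β-carbon of the enol ether and the only nucleophilic CH of the 4-alkoxy-2-quinolone.

Step 3
Reactants: 4 ethyl 2-[(3-bromo-1-methyl-2-oxo-1,2-dihydroquinolin-4-yl)oxy]-2-methylpropanoate; 5 4-methylpenta-1,3-diene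
Product: 6 ethyl 2-methyl-2-({1-methyl-3-[(1E)-4-methylpenta-1,3-dien-1-yl]-2-oxo-1,2-dihydroquinolin-4-yl}oxy)propanoate
Conditions: 5 (3 equiv), Pd(OAc)2 (5 mol %), P(o-tol)3, Et3N, DMF, 100 °C, sealed tube
Reagents that add atoms: none
Why: Heck–Mizoroki reaction: after oxidative addition of the C3–Br bond the aryl group adds to the unsubstituted terminus of diene 5 and β-hydride elimination of the benzylic hydrogen restores the diene in conjugation with the ring as the (E)-isomer, the ester being inert.

Step 4
Reactants: 6 ethyl 2-methyl-2-({1-methyl-3-[(1E)-4-methylpenta-1,3-dien-1-yl]-2-oxo-1,2-dihydroquinolin-4-yl}oxy)propanoate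
Product: 7 2-methyl-2-({1-methyl-3-[(1E)-4-methylpenta-1,3-dien-1-yl]-2-oxo-1,2-dihydroquinolin-4-yl}oxy)propanal
Conditions: i-Bu2AlH (1.2 equiv), CH2Cl2, −78 °C; then aqueous potassium sodium tartrate
Reagents that add atoms: none
Why: Partial reduction of the ester with i-Bu2AlH: the aluminium hemiacetal of the hindered α-aryloxy ester is stable at −78 °C and releases the aldehyde only on work-up, while the aromatic lactam and the diene are not attacked.

Step 5
Reactants: 1 4-hydroxy-1-methylquinolin-2(1H)-one
Product: 8 4-methoxy-1-methylquinolin-2(1H)-one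
Conditions: dimethyl sulfate, K2CO3, acetone, reflux
Reagents that add atoms: dimethyl sulfate, COS(=O)(=O)OC
Why: Williamson O-methylation of the vinylogous acid with dimethyl sulfate, which takes place at O4 under K2CO3 in acetone and leaves the lactam untouched.

Step 6
Reactants: 7 2-methyl-2-({1-methyl-3-[(1E)-4-methylpenta-1,3-dien-1-yl]-2-oxo-1,2-dihydroquinolin-4-yl}oxy)propanal; 8 4-methoxy-1-methylquinolin-2(1H)-one
Product: 11 CNP0107253.2 (target; C-a R; C-b S; C-c S), via cis-fused cycloadduct 9 (not isolated), via hydroxy methoxy intermediate 10 (not isolated)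
Conditions: 8 (2 equiv), HN[P(=NSO2CF3)(O2C20H10Ar2)]2 with Ar = 3,5-(CF3)2C6H3 (BINOL-derived imidodiphosphorimidate, 10 mol %, enantiomer chosen for (S,S)-9), 5 Å molecular sieves, CHCl3, −40 °C, then 40 °C
Reagents that add atoms: none
Why: Proposed new method: the acid activates the aldehyde of 7, the diene terminus C-c (nucleophilic because of the 4,4-dimethyl substitution) attacks C-b in an asynchronous oxa-[4+2] (Prins-type) cyclisation to 9, the acid then ionises the tertiary allylic C–O bond of 9, the allyl cation alkylates the nucleophilic C3 of 8 at its secondary end C-a to give 10, and the freed hydroxyl O-1 displaces methoxide at C4 of the protonated quinolone A by addition–elimination. The closest known reaction types are the imidodiphosphorimidate-catalysed asymmetric [4+2] cycloaddition of aldehydes with simple dienes and Prins/Friedel–Crafts cascades, ended here by a vinylogous transesterification. Ring 2 closes by 6-exo-trig attack of the diene terminus on the aldehyde carbon (bond C-b–C-c), and ring 1 closes by 6-endo-trig conjugate addition of O-1 to C4 of quinolone A (C3=C4 lies in the forming ring) followed by loss of methanol (bond O-1–C4). C-b and C-c are set in the cyclisation, where the ortho-disubstituted arene tether should enforce the cis ring fusion and the chiral counter-anion should select the aldehyde face that gives the (S,S) fusion. C-a is set in the C-allylation: with the C-c hydrogen in the plane of the allyl cation (1,3-allylic strain) the nucleophile should add anti to quinolone B, which gives the R centre with the isobutenyl group on the convex face, and since the C-allylation is reversible under the acid the ring closure should drain the minor epimer. The step needs carbonyl activation to outrun protonation of the diene (low temperature, confined acid), attack at the secondary and not the tertiary end of the allyl cation (sterics, trisubstituted alkene kept) and alkoxy exchange at C4 of quinolone A and not of quinolone B (only there a small methoxide leaves through a 6-membered transition state).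

**Compound list**

1 | 4-hydroxy-1-methylquinolin-2(1H)-one | Cn1c(=O)cc(O)c2ccccc12 | starting material
2 | ethyl 2-bromo-2-methylpropanoate | CCOC(=O)C(C)(C)Br | starting material
3 | ethyl 2-methyl-2-[(1-methyl-2-oxo-1,2-dihydroquinolin-4-yl)oxy]propanoate | CCOC(=O)C(C)(C)Oc1cc(=O)n(C)c2ccccc12 | intermediate
4 | ethyl 2-[(3-bromo-1-methyl-2-oxo-1,2-dihydroquinolin-4-yl)oxy]-2-methylpropanoate | CCOC(=O)C(C)(C)Oc1c(Br)c(=O)n(C)c2ccccc12 | intermediate
5 | 4-methylpenta-1,3-diene | C=CC=C(C)C | starting material
6 | ethyl 2-methyl-2-({1-methyl-3-[(1E)-4-methylpenta-1,3-dien-1-yl]-2-oxo-1,2-dihydroquinolin-4-yl}oxy)propanoate | CCOC(=O)C(C)(C)Oc1c(/C=C/C=C(C)C)c(=O)n(C)c2ccccc12 | intermediate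
7 | 2-methyl-2-({1-methyl-3-[(1E)-4-methylpenta-1,3-dien-1-yl]-2-oxo-1,2-dihydroquinolin-4-yl}oxy)propanal | O=CC(C)(C)Oc1c(/C=C/C=C(C)C)c(=O)n(C)c2ccccc12 | intermediate
8 | 4-methoxy-1-methylquinolin-2(1H)-one | COc1cc(=O)n(C)c2ccccc12 | intermediate
9 | cis-fused cycloadduct: a 2,2-dimethyl-3,6-dihydro-2H-pyran ring (O-1 bonded to C-b and to the former diene CMe2 carbon, C-a=CH double bond in this ring) fused across C-b–C-c to ring 2 of the 2,2,6-trimethylpyrano[3,2-c]quinolin-5-one; C-b S, C-c S | CC1(C)C=C[C@@H]2[C@H](O1)C(C)(C)Oc3c2c(=O)n(C)c2ccccc32 | intermediate (not isolated)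
10 | 3-{(1R)-1-[(3S,4S)-3-hydroxy-2,2,6-trimethyl-5-oxo-3,4,5,6-tetrahydro-2H-pyrano[3,2-c]quinolin-4-yl]-3-methylbut-2-en-1-yl}-4-methoxy-1-methylquinolin-2(1H)-one | CC(C)=C[C@@H](c1c(OC)c2ccccc2n(C)c1=O)[C@H]1c2c(c3ccccc3n(C)c2=O)OC(C)(C)[C@H]1O | intermediate (not isolated)
11 | CNP0107253.2: cis-fused bis(pyrano[3,2-c]quinolinone) in which ring 1 (O-1, C-b, C-c, C-a, C3 and C4 of quinolone A) and ring 2 (gem-dimethylpyran on quinolone B) share C-b–C-c; C-a R (2-methylprop-1-enyl on the convex face), C-b S, C-c S | CC(C)=C[C@H]1c2c(c3ccccc3n(C)c2=O)O[C@H]2[C@@H]1c1c(c3ccccc3n(C)c1=O)OC2(C)C | target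

Total step count: 6. Longest linear sequence: 5 steps (steps 1 to 4, then step 6).

**Steps most likely to fail**

Step 6: the three acid-driven events may fail to keep pace in one flask. The cyclisation may control the ring-fusion geometry or the aldehyde face poorly, the allyl cation may be lost to proton elimination or oligomerisation before C-allylation, or the alkoxy exchange may stall under the confined acid. The fallback uses known chemistry, sets out from 7 and comes back at 11. Aldehyde 7 alone is cyclised with the same imidodiphosphorimidate at −40 °C (catalytic asymmetric aldehyde–diene [4+2] cycloaddition) and cycloadduct 9 is isolated and purified. Then 9 and 8 are treated with BF3·OEt2 in CH2Cl2 at −78 °C (Ferrier-type allylic C-alkylation of the dihydropyran) to give isolated alcohol 10. Finally 10 is closed with catalytic camphorsulfonic acid in toluene at 80 °C over 5 Å molecular sieves (vinylogous transesterification) to 11. This fallback makes no further compound: none F0.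

Step 1: elimination of the tertiary bromo ester to the methacrylate and attack through C3 may outrun O-alkylation. The fallback sets out from 1 and comes back at 3. Compound 1 is converted with POCl3 at 90 °C into 4-chloro-1-methylquinolin-2(1H)-one F1. The chloride is then displaced by addition–elimination with the sodium alkoxide of ethyl 2-hydroxy-2-methylpropanoate (NaH, THF, 60 °C) to give 3.

Step 3: insertion at the hindered bromide may be slow, and β-hydride elimination on the methyl side of the allylpalladium intermediate would give diene isomers. The fallback sets out from 4 and comes back at 6. Bromine–magnesium exchange of 4 with i-PrMgCl·LiCl (THF, −40 °C) and a quench with DMF give ethyl 2-[(3-formyl-1-methyl-2-oxo-1,2-dihydroquinolin-4-yl)oxy]-2-methylpropanoate F2. Wittig olefination with the ylide from (3-methylbut-2-en-1-yl)triphenylphosphonium bromide and KN(SiMe3)2 (THF, −78 °C to 20 °C), followed by I2-catalysed equilibration to the (E)-isomer, gives 6.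

Further compounds
F0 | step 6 | none | none
F1 | step 1 | 4-chloro-1-methylquinolin-2(1H)-one | Cn1c(=O)cc(Cl)c2ccccc12
F2 | step 3 | ethyl 2-[(3-formyl-1-methyl-2-oxo-1,2-dihydroquinolin-4-yl)oxy]-2-methylpropanoate | CCOC(=O)C(C)(C)Oc1c(C=O)c(=O)n(C)c2ccccc12
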